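**Plan**

1. Retrosynthesis: the two interflavan bonds (middle C4–bottom C6, then top C4–middle C6) are cut as flavan-4-yl cation arylations; top and bottom units are (−)-epicatechin, and bromine caps enforce the 4→6 regiochemistry.
2. The middle unit is built, not taken from the pool: its ring C is cut at O1–C8a and C2–C3, back to aldehyde 8 (O1=C2 plus ring B) and aryl ketone 6 (C3–C4–C4a–C8a).
3. Enabling feature: in ring A of the middle unit C8a is ortho to C4. With C4 as a ketone, C8a–F is a vinylogous acyl fluoride and C3 an enolisable α-benzyloxy carbon, so silyl enol ether 7 is a benzo-fused 1-fluoro-3-silyloxy-diene for the C2=O1 bond.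
4. Forward: symmetric 3,5-bis(benzyloxy)fluorobenzene → dibromide (one Br becomes the C4a–C4 bond, the other the C8 cap) → ketone → enol silane → fluoride-relay aldol/SNAr annulation (ring C) → 4-ol → 4β-thioether as latent C4 cation.
5. Assembly: doubly capped top cation + middle C6 (hard activation), then thiophilic activation of middle C4 + bottom C6, then one global hydrogenolysis.
6. Stereochemistry: top and bottom from (−)-epicatechin; middle C2/C3 from a catalyst-controlled syn aldol (cis survives because O1–C8a closure touches neither centre); both interflavan C4 centres by attack anti to the 3-oxygen (4β).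

Key step: step 5

Remark: 1, 4, 8 and 13 are taken as purchasable. C4 of 11 is drawn as the 4α-alcohol; either epimer would serve, because C4 is ionised in step 6.

**Step 1**
Reactants: 1 1,3,5-trifluorobenzene
Product: 2 1,3-bis(benzyloxy)-5-fluorobenzene
Conditions: BnOH (2.1 equiv), NaH, NMP, 0 → 100 °C
Reagents that add atoms: benzyl alcohol, OCc1ccccc1
Why: Twofold SNAr by benzyloxide; each benzyloxy group is meta to the remaining fluorines and slows the next substitution, so two equivalents should stop at the monofluoride, and no stereocentre is involved.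

**Step 2**
Reactants: 2 1,3-bis(benzyloxy)-5-fluorobenzene
Product: 3 1,5-bis(benzyloxy)-2,4-dibromo-3-fluorobenzene
Conditions: NBS (2.05 equiv), MeCN, 0 °C → rt
Reagents that add atoms: N-bromosuccinimide, O=C1CCC(=O)N1Br
Why: Electrophilic aromatic bromination para to each benzyloxy group (the two positions flanking fluorine), the position between the two ethers being the least reactive as in 1,3-dialkoxybenzenes, which should give a dibromide with a mirror plane.

**Step 3**
Reactants: 3 1,5-bis(benzyloxy)-2,4-dibromo-3-fluorobenzene; 4 2-(benzyloxy)-N-methoxy-N-methylacetamide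
Product: 6 2-(benzyloxy)-1-[4,6-bis(benzyloxy)-3-bromo-2-fluorophenyl]ethan-1-one, via arylmagnesium chloride 5 (not isolated)
Conditions: iPrMgCl·LiCl (1.05 equiv), THF, −20 → 0 °C; then 4, 0 °C; aq. NH4Cl
Reagents that add atoms: none
Why: Bromine–magnesium exchange (either bromine, by symmetry) gives an ortho-fluoroaryl Grignard reagent that should be stable below 0 °C and is acylated once by the Weinreb amide through its chelated tetrahedral adduct; the bromine left over becomes the C8 cap of ring A.

**Step 4**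
Reactants: 6 2-(benzyloxy)-1-[4,6-bis(benzyloxy)-3-bromo-2-fluorophenyl]ethan-1-one
Product: 7 (Z)-trimethylsilyl enol ether of 6
Conditions: TMSOTf, Et3N, CH2Cl2, 0 °C; used crude
Reagents that add atoms: trimethylsilyl triflate, C[Si](C)(C)OS(=O)(=O)C(F)(F)F
Why: Soft enolisation of the only enolisable position with silyl triflate and amine should give the silyl enol ether (Z expected; the geometry is not critical for step 5).

**Step 5**
Reactants: 7 (Z)-trimethylsilyl enol ether (1.15 equiv); 8 3,4-bis(benzyloxy)benzaldehyde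
Product: 11 3,5,7,3′,4′-penta-O-benzyl-8-bromo-4α-hydroxyepicatechin (2R,3R,4R; all-cis), via silylated syn-aldol 9 (not isolated), via cis-flavanone 10 (not isolated)
Conditions: N-(9-anthracenylmethyl)-O-benzylcinchonidinium bifluoride (10 mol %), THF, −78 → −40 °C; then LiBH4, −78 °C; aq. NH4Cl
Reagents that add atoms: none
Why: Proposed new method: bifluoride removes the silyl group of 7 and the ion-paired enolate adds with C3 to the aldehyde carbon C2 of 8 (Mukaiyama-type aldol through an open, antiperiplanar transition state); the alkoxide O1 so formed, or the silicate that fluoride makes from silyl ether 9, attacks C8a of ring A, where fluorine is ortho to the C4 ketone (a vinylogous acyl fluoride) and to bromine while both benzyloxy groups are meta, and the fluoride expelled from the Meisenheimer intermediate restarts the cycle, so that the balance is 7 + 8 → 10 + Me3SiF with fluoride as chain carrier. The closest known reaction types are the quaternary-ammonium-bifluoride-catalysed Mukaiyama aldol of ketone silyl enol ethers with aromatic aldehydes and the fluoride-catalysed SNAr etherification of silyl ethers with aryl fluorides; taken together, 7 behaves as a benzo-fused 1-fluoro-3-silyloxy-diene in a stepwise hetero-Diels–Alder annulation with the C2=O1 bond. Ring C closes by a 6-exo attack of O1 on the arene carbon C8a (addition–elimination), which does not touch C2 or C3. C2 and C3 are set in the aldol step: the open transition state of the unsolvated enolate should give the syn aldolate, which is the 2,3-cis (epi) series after closure, and the cinchonidinium cation paired with the enolate is relied on to expose the Si face of the aldehyde, which gives 2R (its cinchonine-derived pseudoenantiomer would give the mirror series). C4 is then set by hydride delivery from LiBH4 anti to the pseudoaxial 3-benzyloxy group (4α-OH), a centre of no consequence since it is ionised in step 6. The step needs cyclisation to outrun retro-aldol cleavage and C3 epimerisation of 10 and needs fluoride, not the C5 benzyloxy group, to leave: the double ortho activation of C8a, the absence of stoichiometric base (fluoride rests as Me3SiF2−) and the cold in-flask reduction of the ketone are meant to secure the first, leaving-group ability the second.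

**Step 6**
Reactants: 11 3,5,7,3′,4′-penta-O-benzyl-8-bromo-4α-hydroxyepicatechin
Product: 12 3,5,7,3′,4′-penta-O-benzyl-8-bromo-4β-(2,6-dimethylphenylthio)epicatechin
Conditions: 2,6-dimethylbenzenethiol (5 equiv), BF3·OEt2, CH2Cl2, −78 → −30 °C
Reagents that add atoms: 2,6-dimethylbenzenethiol, Cc1cccc(C)c1S
Why: SN1 thioetherification: BF3 ionises the C4 alcohol to the ring-A-stabilised flavan-4-yl cation, which the thiol in excess should trap anti to the 3-benzyloxy group (4β, as in thiolysis) faster than C6 of a second molecule can.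

**Step 7**
Reactants: 13 (−)-epicatechin
Product: 14 5,7,3′,4′-tetra-O-benzyl-(−)-epicatechin
Conditions: BnBr (4.2 equiv), K2CO3, DMF, 0 °C → rt
Reagents that add atoms: benzyl bromide, BrCc1ccccc1
Why: Williamson etherification of the four phenols with carbonate base, which leaves the aliphatic 3-hydroxyl and both stereocentres untouched.

**Step 8**
Reactants: 14 5,7,3′,4′-tetra-O-benzyl-(−)-epicatechin
Product: 15 5,7,3′,4′-tetra-O-benzyl-4β-(2-ethoxyethoxy)epicatechin
Conditions: DDQ (2 equiv), 2-ethoxyethanol, CH2Cl2, rt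
Reagents that add atoms: 2-ethoxyethanol, CCOCCO
Why: Benzylic C4–H oxidation by hydride abstraction with DDQ gives the ring-A-stabilised C4 cation, which the alcohol should trap anti to the 3-hydroxyl (4β, 3,4-trans).

**Step 9**
Reactants: 15 5,7,3′,4′-tetra-O-benzyl-4β-(2-ethoxyethoxy)epicatechin
Product: 16 5,7,3′,4′-tetra-O-benzyl-6,8-dibromo-4β-(2-ethoxyethoxy)epicatechin
Conditions: NBS (2.2 equiv), NaHCO3, CH2Cl2, −20 °C → rt
Reagents that add atoms: N-bromosuccinimide, O=C1CCC(=O)N1Br
Why: Electrophilic bromination of both free positions of the phloroglucinol-type ring A (C8, then C6), ring B being far less activated, so that the later cation has no nucleophilic site of its own.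

**Step 10**
Reactants: 16 capped top electrophile (1.3 equiv); 12 middle-unit thioether
Product: 17 top–middle dimer thioether (4β→6 linked; 6,8-dibromo top unit; 8-bromo-4β-arylthio middle unit)
Conditions: TMSOTf (0.3 equiv), CH2Cl2, −78 °C; Et3N quench
Reagents that add atoms: none
Why: Friedel–Crafts-type arylation of a flavan-4-yl cation (interflavan bond formation) under hard activation: the cation from 16 cannot attack its own capped ring A, the C4–S bond of 12 should be left alone by the silyl triflate, C6 is the only free ring A position of 12, and attack anti to the 3-hydroxyl gives the 4β→6 bond.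

**Step 11**
Reactants: 14 5,7,3′,4′-tetra-O-benzyl-(−)-epicatechin
Product: 18 5,7,3′,4′-tetra-O-benzyl-8-bromo-(−)-epicatechin
Conditions: NBS (1.0 equiv), CH2Cl2, −78 °C
Reagents that add atoms: N-bromosuccinimide, O=C1CCC(=O)N1Br
Why: Electrophilic bromination at C8, the more reactive ring A position of tetra-O-benzyl flavan-3-ols, which leaves C6 as the only nucleophilic carbon.

**Step 12**
Reactants: 17 top–middle dimer thioether; 18 8-bromo bottom nucleophile (2.5 equiv)
Product: 19 trideca-O-benzyl-tetrabromo trimer (4β→6 and 4β→6 linked)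
Conditions: AgBF4 (2 equiv), THF/CH2Cl2, −20 → 0 °C
Reagents that add atoms: none
Why: Thiophilic activation of the 4-thioether by AgBF4 gives the middle-unit C4 cation, which has no free ring A position within 17 to attack and should be captured by C6 of 18 (C8 capped) anti to the 3-benzyloxy group, which sets the second 4β→6 bond.

**Step 13**
Reactants: 19 trideca-O-benzyl-tetrabromo trimer
Product: 20 epicatechin-(4β→6)-epicatechin-(4β→6)-epicatechin (target)
Conditions: H2 (1 atm), Pd(OH)2/C, Et3N, THF/MeOH/H2O, rt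
Reagents that add atoms: none
Why: Hydrogenolysis of the thirteen benzyl ethers and hydrodebromination of the four aryl bromides over Pd(OH)2, with triethylamine to buffer HBr so that the acid-labile interflavan bonds and all eight stereocentres stay untouched.

**Compound list**

1 | 1,3,5-trifluorobenzene | Fc1cc(F)cc(F)c1 | starting material
2 | 1,3-bis(benzyloxy)-5-fluorobenzene | Fc1cc(OCc2ccccc2)cc(OCc2ccccc2)c1 | intermediate
3 | 1,5-bis(benzyloxy)-2,4-dibromo-3-fluorobenzene | Fc1c(Br)c(OCc2ccccc2)cc(OCc2ccccc2)c1Br | intermediate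
4 | 2-(benzyloxy)-N-methoxy-N-methylacetamide | CON(C)C(=O)COCc1ccccc1 | starting material
5 | [4,6-bis(benzyloxy)-3-bromo-2-fluorophenyl]magnesium chloride (LiCl complex) | Cl[Mg]c1c(F)c(Br)c(OCc2ccccc2)cc1OCc1ccccc1 | intermediate
6 | 2-(benzyloxy)-1-[4,6-bis(benzyloxy)-3-bromo-2-fluorophenyl]ethan-1-one | O=C(COCc1ccccc1)c1c(F)c(Br)c(OCc2ccccc2)cc1OCc1ccccc1 | intermediate
7 | (Z)-{[2-(benzyloxy)-1-[4,6-bis(benzyloxy)-3-bromo-2-fluorophenyl]ethenyl]oxy}trimethylsilane | C[Si](C)(C)O/C(=C\OCc1ccccc1)c1c(F)c(Br)c(OCc2ccccc2)cc1OCc1ccccc1 | intermediate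
8 | 3,4-bis(benzyloxy)benzaldehyde | O=Cc1ccc(OCc2ccccc2)c(OCc2ccccc2)c1 | starting material
9 | (2S,3R)-2-(benzyloxy)-1-[4,6-bis(benzyloxy)-3-bromo-2-fluorophenyl]-3-[3,4-bis(benzyloxy)phenyl]-3-(trimethylsilyloxy)propan-1-one (syn) | c1c(OCc4ccccc4)c(Br)c(F)c(c1OCc1ccccc1)C(=O)[C@@H](OCc1ccccc1)[C@@H](c1ccc(OCc4ccccc4)c(OCc4ccccc4)c1)O[Si](C)(C)C | intermediate
10 | (2R,3S)-3,5,7-tris(benzyloxy)-2-[3,4-bis(benzyloxy)phenyl]-8-bromo-2,3-dihydro-4H-chromen-4-one (2,3-cis) | c1c(OCc4ccccc4)c(Br)c2c(c1OCc1ccccc1)C(=O)[C@@H](OCc1ccccc1)[C@@H](c1ccc(OCc4ccccc4)c(OCc4ccccc4)c1)O2 | intermediate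
11 | 3,5,7,3′,4′-penta-O-benzyl-8-bromo-4α-hydroxyepicatechin; (2R,3R,4R)-3,5,7-tris(benzyloxy)-2-[3,4-bis(benzyloxy)phenyl]-8-bromochroman-4-ol | c1c(OCc4ccccc4)c(Br)c2c(c1OCc1ccccc1)[C@@H](O)[C@@H](OCc1ccccc1)[C@@H](c1ccc(OCc4ccccc4)c(OCc4ccccc4)c1)O2 | intermediate
12 | 3,5,7,3′,4′-penta-O-benzyl-8-bromo-4β-(2,6-dimethylphenylthio)epicatechin (2α-aryl, 3α-OBn, 4β-S) | c1c(OCc4ccccc4)c(Br)c2c(c1OCc1ccccc1)[C@H](Sc1c(C)cccc1C)[C@@H](OCc1ccccc1)[C@@H](c1ccc(OCc4ccccc4)c(OCc4ccccc4)c1)O2 | intermediate
13 | (−)-epicatechin, (2R,3R) | O[C@@H]1Cc2c(O)cc(O)cc2O[C@@H]1c1ccc(O)c(O)c1 | starting material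
14 | 5,7,3′,4′-tetra-O-benzyl-(−)-epicatechin | O[C@@H]1Cc2c(OCc3ccccc3)cc(OCc3ccccc3)cc2O[C@@H]1c1ccc(OCc2ccccc2)c(OCc2ccccc2)c1 | intermediate
15 | 5,7,3′,4′-tetra-O-benzyl-4β-(2-ethoxyethoxy)epicatechin (2,3-cis, 3,4-trans) | c5ccccc5COc1cc(OCc5ccccc5)c2c(c1)O[C@H](c1ccc(OCc5ccccc5)c(OCc5ccccc5)c1)[C@H](O)[C@H]2OCCOCC | intermediate
16 | 5,7,3′,4′-tetra-O-benzyl-6,8-dibromo-4β-(2-ethoxyethoxy)epicatechin | c5ccccc5COc1c(Br)c(OCc5ccccc5)c2c(c1Br)O[C@H](c1ccc(OCc5ccccc5)c(OCc5ccccc5)c1)[C@H](O)[C@H]2OCCOCC | intermediate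
17 | [5,7,3′,4′-tetra-O-benzyl-6,8-dibromoepicatechin]-(4β→6)-[3,5,7,3′,4′-penta-O-benzyl-8-bromo-4β-(2,6-dimethylphenylthio)epicatechin] | c5ccccc5COc1c(Br)c(OCc5ccccc5)c2c(c1Br)O[C@H](c1ccc(OCc5ccccc5)c(OCc5ccccc5)c1)[C@H](O)[C@H]2c1c(OCc4ccccc4)c(Br)c2c(c1OCc1ccccc1)[C@H](Sc1c(C)cccc1C)[C@@H](OCc1ccccc1)[C@@H](c1ccc(OCc4ccccc4)c(OCc4ccccc4)c1)O2 | intermediate
18 | 5,7,3′,4′-tetra-O-benzyl-8-bromo-(−)-epicatechin | O[C@@H]1Cc2c(OCc3ccccc3)cc(OCc3ccccc3)c(Br)c2O[C@@H]1c1ccc(OCc2ccccc2)c(OCc2ccccc2)c1 | intermediate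
19 | [5,7,3′,4′-tetra-O-benzyl-6,8-dibromoepicatechin]-(4β→6)-[3,5,7,3′,4′-penta-O-benzyl-8-bromoepicatechin]-(4β→6)-[5,7,3′,4′-tetra-O-benzyl-8-bromoepicatechin] | c5ccccc5COc1c(Br)c(OCc5ccccc5)c2c(c1Br)O[C@H](c1ccc(OCc5ccccc5)c(OCc5ccccc5)c1)[C@H](O)[C@H]2c1c(OCc4ccccc4)c(Br)c2c(c1OCc1ccccc1)[C@H](c1c(OCc4ccccc4)c(Br)c3c(c1OCc1ccccc1)C[C@@H](O)[C@@H](c1ccc(OCc4ccccc4)c(OCc4ccccc4)c1)O3)[C@@H](OCc1ccccc1)[C@@H](c1ccc(OCc4ccccc4)c(OCc4ccccc4)c1)O2 | intermediate
20 | epicatechin-(4β→6)-epicatechin-(4β→6)-epicatechin (CNP0163146.2) | Oc1cc(O)c2c(c1)O[C@H](c1ccc(O)c(O)c1)[C@H](O)[C@H]2c1c(O)cc2c(c1O)[C@H](c1c(O)cc3c(c1O)C[C@@H](O)[C@@H](c1ccc(O)c(O)c1)O3)[C@@H](O)[C@@H](c1ccc(O)c(O)c1)O2 | target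

**Step count and risks**

Total step count: 13. Longest linear sequence: 9 steps (steps 1, 2, 3, 4, 5, 6, 10, 12, 13).

Step 5 (proposed new method). What may go wrong: retro-aldol cleavage of the aldolate before ring closure, with loss of the syn relationship and of enantiomeric purity; epimerisation at C3 of flavanone 10 before the hydride quench; poor facial selectivity of the ion-paired enolate. The fallback uses known reaction types and separates the two bond formations. It sets out from 6 and comes back at 11. Ketone 6 is enolised with diisopinocampheylboron triflate (the antipode that directs attack to the Si face of 8) and iPr2NEt in CH2Cl2 at −78 °C, and the (Z)-boron enolate is combined with 8 through a closed Zimmerman–Traxler transition state to give the syn-aldol (2S,3R)-2-(benzyloxy)-1-[4,6-bis(benzyloxy)-3-bromo-2-fluorophenyl]-3-[3,4-bis(benzyloxy)phenyl]-3-hydroxypropan-1-one F1. Evans–Saksena reduction (Me4NBH(OAc)3, MeCN/AcOH, −30 °C) removes the ketone before any alkoxide is made and should give the 1,3-anti, 2,3-syn diol F2. KH with 18-crown-6 in THF/DMF at 0 °C → rt then closes ring C by intramolecular SNAr of the benzylic alkoxide on the aryl fluoride, whose alkoxy groups are meta, to give 11.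

Step 10. What may go wrong: slow attack by the hindered, bromine-deactivated C6 of 12, so that the cation from 16 eliminates to the flav-3-ene; or partial activation of the C4–S bond by the silyl triflate and oligomerisation of 12. The fallback reverses the order of assembly and needs no thioether. It sets out from 11 and comes back at 19. Alcohol 11 is added slowly to 18 (3 equiv) and BF3·OEt2 in CH2Cl2 at −78 °C; the excess of 18 is there to outcompete self-condensation of 11 at its own C6. This should give the middle–bottom dimer [3,5,7,3′,4′-penta-O-benzyl-8-bromoepicatechin]-(4β→6)-[5,7,3′,4′-tetra-O-benzyl-8-bromoepicatechin] F3. Its only free ring A position is C6 of the middle unit, which is then coupled with the cation from 16 (TMSOTf, CH2Cl2, −78 °C) to give 19.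

Step 12. What may go wrong: incomplete or unselective thiophilic activation; cleavage of the new top–middle bond by the acid set free; elimination of the crowded cation before the capped C6 of 18 arrives. The fallback changes the activation mode. It sets out from 17 and comes back at 19. The sulfide is oxidised with mCPBA (1 equiv, CH2Cl2, −78 °C) to the sulfoxide of 17 F4 (mixture at sulfur). F4 is activated with Tf2O and 2,6-di-tert-butyl-4-methylpyridine in CH2Cl2 at −78 °C in the presence of 18; sulfoxide activation is a known way to release such cations under buffered, metal-free conditions, and it should give 19.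

**Further compounds**

F1 | step 5 | (2S,3R)-2-(benzyloxy)-1-[4,6-bis(benzyloxy)-3-bromo-2-fluorophenyl]-3-[3,4-bis(benzyloxy)phenyl]-3-hydroxypropan-1-one (syn-aldol) | c1c(OCc4ccccc4)c(Br)c(F)c(c1OCc1ccccc1)C(=O)[C@@H](OCc1ccccc1)[C@@H](c1ccc(OCc4ccccc4)c(OCc4ccccc4)c1)O
F2 | step 5 | 2-(benzyloxy)-1-[4,6-bis(benzyloxy)-3-bromo-2-fluorophenyl]-3-[3,4-bis(benzyloxy)phenyl]propane-1,3-diol (1,3-anti, 2,3-syn) | c1c(OCc4ccccc4)c(Br)c(F)c(c1OCc1ccccc1)[C@@H](O)[C@@H](OCc1ccccc1)[C@@H](c1ccc(OCc4ccccc4)c(OCc4ccccc4)c1)O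
F3 | step 10 | [3,5,7,3′,4′-penta-O-benzyl-8-bromoepicatechin]-(4β→6)-[5,7,3′,4′-tetra-O-benzyl-8-bromoepicatechin] | c1c(OCc4ccccc4)c(Br)c2c(c1OCc1ccccc1)[C@H](c1c(OCc4ccccc4)c(Br)c3c(c1OCc1ccccc1)C[C@@H](O)[C@@H](c1ccc(OCc4ccccc4)c(OCc4ccccc4)c1)O3)[C@@H](OCc1ccccc1)[C@@H](c1ccc(OCc4ccccc4)c(OCc4ccccc4)c1)O2
F4 | step 12 | sulfoxide of 17 (4β-(2,6-dimethylphenylsulfinyl), mixture at sulfur) | c5ccccc5COc1c(Br)c(OCc5ccccc5)c2c(c1Br)O[C@H](c1ccc(OCc5ccccc5)c(OCc5ccccc5)c1)[C@H](O)[C@H]2c1c(OCc4ccccc4)c(Br)c2c(c1OCc1ccccc1)[C@H](S(=O)c1c(C)cccc1C)[C@@H](OCc1ccccc1)[C@@H](c1ccc(OCc4ccccc4)c(OCc4ccccc4)c1)O2
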